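TBS = tert-butyldimethylsilyl. Cyclohexene numbering: C1'' carries the 4-methylpent-3-enyl chain, C3'' the flavanone, C4'' the aroyl group, C5'' the aryl group.

## Retrosynthetic overview
1. The target comes from its heptasilyl ether by fluoride deprotection, which uses neither acid nor base.
2. Both non-aromatic rings are opened together: retro-Diels–Alder (C3''–C4'', C5''–C6'') and retro-oxa-Michael (O1–C2). This gives two achiral open-chain chalcones, a 2'-hydroxychalcone dienophile and a dienyl chalcone.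
3. Forward, both rings close in one flask: the pyranone first (sets C2), then the cyclohexene (sets C3'', C4'', C5'').
4. Both chalcones come from the same silylated 2,4-dihydroxybenzaldehyde by Claisen–Schmidt condensation. The diene comes from myrcene by a Heck reaction.
5. The oxygen that becomes O1 is singled out on iodophloroacetophenone by silylating all three OH groups and then removing one silyl group under chelation control.

Assumption (sense of induction): the quinidine-derived thiourea is taken to give (2S); if a first run shows the opposite sense, the quinine-derived pseudo-enantiomer is used and nothing else changes. The route is written for the VANOL enantiomer that gives the (3''R,4''R,5''S) adduct, to be identified in a first run.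

## Route

Step 1
Reactants: 1 2,4-dihydroxybenzaldehyde
Product: 2 2,4-bis(TBS-oxy)benzaldehyde
Conditions: TBSCl (2.5 equiv), imidazole (5 equiv), DMF, rt, 12 h
Reagents that add atoms: tert-butyldimethylsilyl chloride, CC(C)(C)[Si](C)(C)Cl
Why: Imidazole-promoted O-silylation with excess reagent also caps the hydrogen-bonded 2-OH, which keeps the aldehyde electrophilic and installs groups that can later be removed without acid or base.

Step 2
Reactants: 3 2,4-dihydroxyacetophenone; 4 prenyl bromide
Product: 5 1-[2,4-dihydroxy-3-(3-methylbut-2-en-1-yl)phenyl]ethanone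
Conditions: KOH (2 equiv), H2O, 0 °C to rt, 24 h
Reagents that add atoms: none
Why: C-alkylation of the ambident resorcinolate in water takes place at C3, the carbon between the two oxygens; the yield is modest, and the 5-prenyl and O-prenyl isomers are removed by chromatography.

Step 3
Reactants: 5 1-[2,4-dihydroxy-3-(3-methylbut-2-en-1-yl)phenyl]ethanone
Product: 6 1-[4-(TBS-oxy)-2-hydroxy-3-(3-methylbut-2-en-1-yl)phenyl]ethanone
Conditions: TBSCl (1.1 equiv), imidazole, CH2Cl2, 0 °C
Reagents that add atoms: tert-butyldimethylsilyl chloride, CC(C)(C)[Si](C)(C)Cl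
Why: This is a chemoselective silylation, because the 2-OH is locked in a hydrogen bond to the ketone and only the 4-OH reacts; the free 2-OH is later needed to bind boron.

Step 4
Reactants: 6 1-[4-(TBS-oxy)-2-hydroxy-3-(3-methylbut-2-en-1-yl)phenyl]ethanone; 2 2,4-bis(TBS-oxy)benzaldehyde
Product: 8 dienophile chalcone (E)-2'-hydroxy-3'-prenyl-2,4,4'-tris(TBS-oxy)chalcone, via racemic aldol adduct 7 (not isolated)
Conditions: LiHMDS (2.3 equiv), THF, −78 °C; 2; −78 to 0 °C; AcOH quench at −40 °C
Reagents that add atoms: none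
Why: Claisen–Schmidt condensation through the lithium phenoxide–enolate dianion (aldol addition, then E1cB loss of LiOH) gives the E-enone, and the aprotic amide base with a cold quench spares the aryl silyl ethers.

Step 5
Reactants: 9 2,4,6-trihydroxyacetophenone
Product: 10 1-(2,4,6-trihydroxy-3-iodophenyl)ethanone
Conditions: NIS (1.0 equiv, slow addition), MeCN, −20 to 0 °C
Reagents that add atoms: N-iodosuccinimide, O=C1CCC(=O)N1I
Why: Electrophilic aromatic iodination; the two open ring positions are equivalent, so one equivalent of NIS gives a single mono-iodide.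

Step 6
Reactants: 10 1-(2,4,6-trihydroxy-3-iodophenyl)ethanone
Product: 11 1-[3-iodo-2,4,6-tris(TBS-oxy)phenyl]ethanone
Conditions: TBSOTf (3.6 equiv), 2,6-lutidine (5 equiv), CH2Cl2, −78 to 0 °C
Reagents that add atoms: tert-butyldimethylsilyl triflate, CC(C)(C)[Si](C)(C)OS(=O)(=O)C(F)(F)F
Why: The silyl triflate is reactive enough to cap even the OH wedged between iodine and acetyl, and both oxygens next to iodine must be blocked so that the later allyl-palladium intermediate is not trapped as a dihydrobenzofuran (Larock-type annulation).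

Step 7
Reactants: 11 1-[3-iodo-2,4,6-tris(TBS-oxy)phenyl]ethanone
Product: 13 1-[6-hydroxy-3-iodo-2,4-bis(TBS-oxy)phenyl]ethanone, via dichloroboron chelate 12 (not isolated)
Conditions: BCl3 (1.05 equiv), CH2Cl2, −78 °C, 30 min; H2O
Reagents that add atoms: boron trichloride, ClB(Cl)Cl
Why: Chelation-directed Lewis-acid cleavage: ketone-bound BCl3 reaches only an ortho O–Si bond (4-OTBS is untouched), and chloride attacks the exposed silicon on O6 rather than the one on O2 wedged between iodine and acetyl, so exactly the oxygen that becomes O1 is freed.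

Step 8
Reactants: 13 1-[6-hydroxy-3-iodo-2,4-bis(TBS-oxy)phenyl]ethanone; 14 myrcene
Product: 15 1-{6-hydroxy-3-[(1E)-7-methyl-3-methylideneocta-1,6-dien-1-yl]-2,4-bis(TBS-oxy)phenyl}ethanone
Conditions: 14 (3 equiv), Pd2(dba)3 (2.5 mol %), P(t-Bu)3·HBF4 (10 mol %), Cy2NMe (2.5 equiv), dioxane, 80 °C
Reagents that add atoms: none
Why: Mizoroki–Heck reaction: aryl-palladium adds to the unsubstituted vinyl terminus of myrcene and β-hydride elimination of a benzylic hydrogen gives the conjugated (E)-1-aryl diene, while the trisubstituted alkene and the remote hydrogen-bonded 6-OH stay out of the reaction.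

Step 9
Reactants: 15 1-{6-hydroxy-3-[(1E)-7-methyl-3-methylideneocta-1,6-dien-1-yl]-2,4-bis(TBS-oxy)phenyl}ethanone; 2 2,4-bis(TBS-oxy)benzaldehyde
Product: 17 dienyl chalcone (E)-6'-hydroxy-3'-[(1E)-7-methyl-3-methylideneocta-1,6-dienyl]-2,2',4,4'-tetrakis(TBS-oxy)chalcone, via racemic aldol adduct 16 (not isolated)
Conditions: LiHMDS (2.4 equiv), THF, −78 °C; 2; −78 to 0 °C; AcOH quench at −40 °C
Reagents that add atoms: none
Why: Claisen–Schmidt condensation of the dianion as in step 4; in the strongly basic aprotic medium the delocalised chalcone phenoxide stays open, and the cold acidic quench delivers the open E-chalcone before any uncatalysed ring closure or O-to-O silyl shift.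

Step 10
Reactants: 17 dienyl chalcone; 8 dienophile chalcone
Product: 19 heptasilyl all-trans adduct (2S;3''R;4''R;5''S), via (2S)-flavanone diene 18 (not isolated)
Conditions: (i) 17, 9-amino(9-deoxy)epi-quinidine 3,5-bis(trifluoromethyl)phenyl thiourea (10 mol %), PhCF3, rt, 36 h; (ii) same flask: 8 (1.2 equiv), VANOL (40 mol %, the enantiomer that delivers 19), B(OPh)3 (55 mol %), 5 Å MS, rt to 40 °C, 72 h
Reagents that add atoms: none
Why: Proposed new method: two orthogonal asymmetric catalysts act in sequence in one flask; first the bifunctional thiourea (quinuclidine activates the only free phenol, 6'-OH, and the thiourea binds the enone C=O) closes the pyranone by 6-endo-trig oxa-Michael addition and sets C2 as S, with 2'-O silylated so that only the 6-dienyl flavanone can form (closest known type: cinchona-catalysed asymmetric cyclisation of 2'-hydroxychalcones and o-enoylphenols), and this closure also removes the diene partner's own enone and chelating OH; then B(OPh)3/VANOL, with boron in excess over the amine so that the quinuclidine is tied up and cannot cyclise 8, chelates 8 through 2'-O and C=O, and the LUMO-lowered enone adds to diene 18 with "ortho" regiochemistry through the exo transition state (the bulky borate–aroyl unit avoids the twisted 2,6-disilyloxyaryl group and the slimmer B-ring lies endo) on the face left open by the vaulted ligand, setting C3''R, C4''R, C5''S all-trans (closest known type: chiral borate-catalysed Diels–Alder reaction of 2'-hydroxychalcones); any (2R) leakage ends up as a separable diastereomer of 19.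

Step 11
Reactants: 19 heptasilyl all-trans adduct
Product: 20 target CNP0256494.1
Conditions: Et3N·3HF (30 equiv), THF/MeCN, rt to 40 °C, 36 h
Reagents that add atoms: none
Why: Fluoride-driven Si–O cleavage in a weakly acidic buffered medium removes all seven silyl groups; no base is present that could epimerise C2 by retro-oxa-Michael opening, and no strong acid that could cyclise the prenyl groups or ketalise the all-trans hydroxy ketone.

## Compound list
1 | 2,4-dihydroxybenzaldehyde | O=Cc1ccc(O)cc1O | starting material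
2 | 2,4-bis(TBS-oxy)benzaldehyde | O=Cc1ccc(O[Si](C)(C)C(C)(C)C)cc1O[Si](C)(C)C(C)(C)C | intermediate
3 | 2,4-dihydroxyacetophenone | CC(=O)c1ccc(O)cc1O | starting material
4 | prenyl bromide (1-bromo-3-methylbut-2-ene) | CC(C)=CCBr | starting material
5 | 1-[2,4-dihydroxy-3-(3-methylbut-2-en-1-yl)phenyl]ethanone | CC(=O)c1ccc(O)c(CC=C(C)C)c1O | intermediate
6 | 1-[4-(TBS-oxy)-2-hydroxy-3-(3-methylbut-2-en-1-yl)phenyl]ethanone | CC(=O)c1ccc(O[Si](C)(C)C(C)(C)C)c(CC=C(C)C)c1O | intermediate
7 | racemic 3-[2,4-bis(TBS-oxy)phenyl]-3-hydroxy-1-[4-(TBS-oxy)-2-hydroxy-3-prenylphenyl]propan-1-one | O=C(CC(O)c1ccc(O[Si](C)(C)C(C)(C)C)cc1O[Si](C)(C)C(C)(C)C)c1ccc(O[Si](C)(C)C(C)(C)C)c(CC=C(C)C)c1O | intermediate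
8 | (E)-3-[2,4-bis(TBS-oxy)phenyl]-1-[4-(TBS-oxy)-2-hydroxy-3-prenylphenyl]prop-2-en-1-one | O=C(/C=C/c1ccc(O[Si](C)(C)C(C)(C)C)cc1O[Si](C)(C)C(C)(C)C)c1ccc(O[Si](C)(C)C(C)(C)C)c(CC=C(C)C)c1O | intermediate
9 | 2,4,6-trihydroxyacetophenone | CC(=O)c1c(O)cc(O)cc1O | starting material
10 | 1-(2,4,6-trihydroxy-3-iodophenyl)ethanone | CC(=O)c1c(O)cc(O)c(I)c1O | intermediate
11 | 1-[3-iodo-2,4,6-tris(TBS-oxy)phenyl]ethanone | CC(=O)c1c(O[Si](C)(C)C(C)(C)C)cc(O[Si](C)(C)C(C)(C)C)c(I)c1O[Si](C)(C)C(C)(C)C | intermediate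
12 | dichloroboron chelate of 13 through O6 and the ketone oxygen (charges depict the dative bond) | CC1=[O+][B-](Cl)(Cl)Oc2cc(O[Si](C)(C)C(C)(C)C)c(I)c(O[Si](C)(C)C(C)(C)C)c12 | intermediate
13 | 1-[6-hydroxy-3-iodo-2,4-bis(TBS-oxy)phenyl]ethanone | CC(=O)c1c(O)cc(O[Si](C)(C)C(C)(C)C)c(I)c1O[Si](C)(C)C(C)(C)C | intermediate
14 | myrcene (7-methyl-3-methylideneocta-1,6-diene) | C=CC(=C)CCC=C(C)C | starting material
15 | 1-{6-hydroxy-3-[(1E)-7-methyl-3-methylideneocta-1,6-dien-1-yl]-2,4-bis(TBS-oxy)phenyl}ethanone | CC(=O)c1c(O)cc(O[Si](C)(C)C(C)(C)C)c(/C=C/C(=C)CCC=C(C)C)c1O[Si](C)(C)C(C)(C)C | intermediate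
16 | racemic β-hydroxy ketone from 15 and 2 | O=C(CC(O)c1ccc(O[Si](C)(C)C(C)(C)C)cc1O[Si](C)(C)C(C)(C)C)c1c(O)cc(O[Si](C)(C)C(C)(C)C)c(/C=C/C(=C)CCC=C(C)C)c1O[Si](C)(C)C(C)(C)C | intermediate
17 | (E)-3-[2,4-bis(TBS-oxy)phenyl]-1-{6-hydroxy-3-[(1E)-7-methyl-3-methylideneocta-1,6-dien-1-yl]-2,4-bis(TBS-oxy)phenyl}prop-2-en-1-one | O=C(/C=C/c1ccc(O[Si](C)(C)C(C)(C)C)cc1O[Si](C)(C)C(C)(C)C)c1c(O)cc(O[Si](C)(C)C(C)(C)C)c(/C=C/C(=C)CCC=C(C)C)c1O[Si](C)(C)C(C)(C)C | intermediate
18 | (2S)-2-[2,4-bis(TBS-oxy)phenyl]-5,7-bis(TBS-oxy)-6-[(1E)-7-methyl-3-methylideneocta-1,6-dien-1-yl]chroman-4-one | CC(C)=CCCC(=C)/C=C/c1c(O[Si](C)(C)C(C)(C)C)cc2c(c1O[Si](C)(C)C(C)(C)C)C(=O)C[C@@H](c1ccc(O[Si](C)(C)C(C)(C)C)cc1O[Si](C)(C)C(C)(C)C)O2 | intermediate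
19 | (2S)-2-[2,4-bis(TBS-oxy)phenyl]-5,7-bis(TBS-oxy)-6-{(1R,5S,6R)-5-[2,4-bis(TBS-oxy)phenyl]-6-[4-(TBS-oxy)-2-hydroxy-3-prenylbenzoyl]-3-(4-methylpent-3-en-1-yl)cyclohex-2-en-1-yl}chroman-4-one (all-trans) | CC(C)=CCCC1=C[C@@H](c2c(O[Si](C)(C)C(C)(C)C)cc3c(c2O[Si](C)(C)C(C)(C)C)C(=O)C[C@@H](c2ccc(O[Si](C)(C)C(C)(C)C)cc2O[Si](C)(C)C(C)(C)C)O3)[C@H](C(=O)c2ccc(O[Si](C)(C)C(C)(C)C)c(CC=C(C)C)c2O)[C@@H](c2ccc(O[Si](C)(C)C(C)(C)C)cc2O[Si](C)(C)C(C)(C)C)C1 | intermediate
20 | (2S)-2-(2,4-dihydroxyphenyl)-6-{(1R,5S,6R)-6-[2,4-dihydroxy-3-prenylbenzoyl]-5-(2,4-dihydroxyphenyl)-3-(4-methylpent-3-en-1-yl)cyclohex-2-en-1-yl}-5,7-dihydroxychroman-4-one | CC(C)=CCCC1=C[C@@H](c2c(O)cc3c(c2O)C(=O)C[C@@H](c2ccc(O)cc2O)O3)[C@H](C(=O)c2ccc(O)c(CC=C(C)C)c2O)[C@@H](c2ccc(O)cc2O)C1 | target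

## Step count and risks
Total: 11 steps. The longest linear sequence is 7 steps (9 → 10 → 11 → 13 → 15 → 17 → 19 → 20).

**Risk 1, step 10.** The two catalysts may interfere with each other, the closure of the hindered chalcone may be slow or poorly selective, or the exo:endo ratio may be low.
- The fallback inverts the order of ring formation and makes the rings in separate operations.
- It sets out from 15. The borate-catalysed Diels–Alder reaction with 8 is run at the acetophenone stage, where no second enone is present and the diene partner is smaller. This gives the acetyl-bearing all-trans adduct F1.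
- LiHMDS-mediated Claisen–Schmidt condensation of its methyl ketone with 2 gives the adduct chalcone F2.
- The thiourea-catalysed oxa-Michael closure then runs on an enantiopure substrate, so the C2 epimer is removed by chromatography. The fallback comes back to the route at 19.

**Risk 2, step 8.** The iodide lies between two silyloxy groups, and the allyl-palladium intermediate may be diverted.
- The fallback replaces the Heck reaction on myrcene by a cross-coupling with a preformed dienyl nucleophile, so no allyl-palladium species is involved.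
- Purchased 6-methylhept-5-en-2-one is converted with LDA and PhNTf2 into 6-methylhepta-1,5-dien-2-yl triflate F3.
- A boron-retaining Heck coupling with vinylboronic acid pinacol ester gives (E)-dienylboronic acid pinacol ester F4.
- Suzuki–Miyaura coupling (SPhos-Pd, K3PO4, toluene) sets out from 13 and comes back at 15.

**Risk 3, step 7.** The O6 versus O2 selectivity of the BCl3 cleavage may be poor.
- The fallback uses a different selectivity principle: nucleophilic stripping by steric access, then chelation-controlled re-silylation.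
- It sets out from 11. K2CO3 in MeOH at 0 °C removes the two singly flanked silyl groups (O4 and O6) and leaves the doubly flanked one, giving 1-[4,6-dihydroxy-3-iodo-2-(TBS-oxy)phenyl]ethanone F5.
- TBSCl (1.05 equiv) with imidazole then silylates only the non-chelated 4-OH, and the fallback comes back at 13.

## Further compounds
F1 | step 10 | 1-{3-[(1R,5S,6R)-5-[2,4-bis(TBS-oxy)phenyl]-6-[4-(TBS-oxy)-2-hydroxy-3-prenylbenzoyl]-3-(4-methylpent-3-en-1-yl)cyclohex-2-en-1-yl]-6-hydroxy-2,4-bis(TBS-oxy)phenyl}ethanone | CC(C)=CCCC1=C[C@@H](c2c(O[Si](C)(C)C(C)(C)C)cc(O)c(C(C)=O)c2O[Si](C)(C)C(C)(C)C)[C@H](C(=O)c2ccc(O[Si](C)(C)C(C)(C)C)c(CC=C(C)C)c2O)[C@@H](c2ccc(O[Si](C)(C)C(C)(C)C)cc2O[Si](C)(C)C(C)(C)C)C1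
F2 | step 10 | (E)-chalcone from F1 and 2 (open form of 19) | CC(C)=CCCC1=C[C@@H](c2c(O[Si](C)(C)C(C)(C)C)cc(O)c(C(=O)/C=C/c3ccc(O[Si](C)(C)C(C)(C)C)cc3O[Si](C)(C)C(C)(C)C)c2O[Si](C)(C)C(C)(C)C)[C@H](C(=O)c2ccc(O[Si](C)(C)C(C)(C)C)c(CC=C(C)C)c2O)[C@@H](c2ccc(O[Si](C)(C)C(C)(C)C)cc2O[Si](C)(C)C(C)(C)C)C1
F3 | step 8 | 6-methylhepta-1,5-dien-2-yl triflate | C=C(CCC=C(C)C)OS(=O)(=O)C(F)(F)F
F4 | step 8 | 2-[(1E)-7-methyl-3-methylideneocta-1,6-dien-1-yl]-4,4,5,5-tetramethyl-1,3,2-dioxaborolane | CC(C)=CCCC(=C)/C=C/B1OC(C)(C)C(C)(C)O1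
F5 | step 7 | 1-[4,6-dihydroxy-3-iodo-2-(TBS-oxy)phenyl]ethanone | CC(=O)c1c(O)cc(O)c(I)c1O[Si](C)(C)C(C)(C)C
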